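**Assumption:** the SMILES is read as (2S) at the flavanone carbon, (S) at the side-chain carbon bonded to C8, (S) at the carbinol carbon and an E alkene. TBS = tert-butyldimethylsilyl, MOM = methoxymethyl.

## Retrosynthetic overview

1. Target ⇐ removal of one MOM and four TBS groups from a protected flavanone, whose C2–aryl bond and (2S) centre come from a rhodium-catalysed asymmetric 1,4-addition of an arylboronic acid (ring B) to a chromone.
2. Chromone (ring C closed onto ring A) ⇐ 2'-hydroxyacetophenone ⇐ bromination and Weinreb acylation at the only free position type of ring A.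
3. Ring A–side chain bond, benzylic stereocentre, E-styrene and free carbinol ⇐ one proposed nickel-catalysed stereospecific ring-opening SN2' arylation of a cis-2,6-disubstituted dihydropyran with an aryl Grignard made by directed metalation between two MOM ethers.
4. cis-Dihydropyran ⇐ ring-closing metathesis ⇐ iridium-catalysed asymmetric allylic etherification of an (S)-homoallylic alcohol (Keck allylation) with a cinnamyl carbonate.
5. Ring order: ring A is bought; the temporary dihydropyran is made and opened; ring C is closed as a chromone; ring B is attached last.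

## Route

Step 1
Reactants: 1 methyl 3-(4-hydroxyphenyl)propanoate
Product: 2 methyl 3-[4-(TBSO)phenyl]propanoate
Conditions: TBSCl, imidazole, DMF, rt
Reagents that add atoms: tert-butyldimethylsilyl chloride, CC(C)(C)[Si](C)(C)Cl
Why: Silyl ether formation masks the acidic phenol before the hydride and organometallic steps; no stereocentre is involved.

Step 2
Reactants: 2 methyl 3-[4-(TBSO)phenyl]propanoate
Product: 3 3-[4-(TBSO)phenyl]propanal
Conditions: i-Bu2AlH (1.05 equiv), CH2Cl2, −78 °C; aq potassium sodium tartrate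
Reagents that add atoms: none
Why: Partial ester reduction stops at the aluminium hemiacetal at −78 °C, which gives the aldehyde on work-up.

Step 3
Reactants: 3 3-[4-(TBSO)phenyl]propanal
Product: 4 (3S)-1-[4-(TBSO)phenyl]hex-5-en-3-ol
Conditions: (R)-BINOL (20 mol %), Ti(OiPr)4 (10 mol %), 4 Å MS, allylSnBu3, CH2Cl2, −20 °C; aq NaHCO3
Reagents that add atoms: allyltributylstannane, C=CC[Sn](CCCC)(CCCC)CCCC
Why: Keck asymmetric allylation, in which the (R)-BINOL–titanium Lewis acid directs allyl transfer to the aldehyde Re face and so sets the (S) carbinol (CIP order OH > allyl > arylethyl).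

Step 4
Reactants: 5 methyl (2E)-3-(4-hydroxyphenyl)prop-2-enoate
Product: 6 methyl (2E)-3-[4-(TBSO)phenyl]prop-2-enoate
Conditions: TBSCl, imidazole, DMF, rt
Reagents that add atoms: tert-butyldimethylsilyl chloride, CC(C)(C)[Si](C)(C)Cl
Why: Phenol silylation as in step 1; the E alkene is untouched.

Step 5
Reactants: 6 methyl (2E)-3-[4-(TBSO)phenyl]prop-2-enoate
Product: 7 (2E)-3-[4-(TBSO)phenyl]prop-2-en-1-ol
Conditions: i-Bu2AlH (2.2 equiv), CH2Cl2, −78 → 0 °C; aq potassium sodium tartrate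
Reagents that add atoms: none
Why: 1,2-Reduction of the enoate by the aluminium hydride gives the allylic alcohol with the E geometry kept.

Step 6
Reactants: 7 (2E)-3-[4-(TBSO)phenyl]prop-2-en-1-ol
Product: 8 tert-butyl (2E)-3-[4-(TBSO)phenyl]prop-2-en-1-yl carbonate
Conditions: Boc2O, DMAP (10 mol %), CH2Cl2, rt
Reagents that add atoms: di-tert-butyl dicarbonate, CC(C)(C)OC(=O)OC(=O)OC(C)(C)C
Why: DMAP-catalysed O-acylation installs the bulky carbonate leaving group needed for allyl–iridium formation.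

Step 7
Reactants: 4 (3S)-1-[4-(TBSO)phenyl]hex-5-en-3-ol; 8 tert-butyl (2E)-3-[4-(TBSO)phenyl]prop-2-en-1-yl carbonate
Product: 11 (3S)-1-[4-(TBSO)phenyl]hex-5-en-3-yl (1S)-1-[4-(TBSO)phenyl]prop-2-en-1-yl ether, via lithium alkoxide 9 (not isolated), via copper alkoxide 10 (not isolated)
Conditions: 4 (1.3 equiv), n-BuLi, THF, 0 °C; CuI; then 8, [Ir(cod)Cl]2 (2 mol %), (Sa,S,S)-binaphthyl bis(1-phenylethyl)phosphoramidite (4 mol %), THF, rt
Reagents that add atoms: none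
Why: Iridium-catalysed asymmetric allylic etherification, in which the copper alkoxide attacks the aryl-bearing allyl terminus (branched selectivity) on the face fixed by the cyclometalated iridium–phosphoramidite, so the new benzylic C–O centre is set (S) by catalyst control (the mirror-image ligand gives the other diastereomer) and the carbinol centre of 4 is untouched.

Step 8
Reactants: 11 (3S)-1-[4-(TBSO)phenyl]hex-5-en-3-yl (1S)-1-[4-(TBSO)phenyl]prop-2-en-1-yl ether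
Product: 12 (2S,6S)-6-[4-(TBSO)phenyl]-2-{2-[4-(TBSO)phenyl]ethyl}-3,6-dihydro-2H-pyran
Conditions: RuCl2(=CHPh)(PCy3)(H2IMes) (second-generation Grubbs catalyst, 3 mol %), CH2Cl2, 40 °C
Reagents that add atoms: none
Why: Ring-closing olefin metathesis joins the two terminal alkenes with loss of ethylene and touches neither stereocentre, so the (S,S) ether becomes the 2,6-cis dihydropyran.

Step 9
Reactants: 13 5-methoxybenzene-1,3-diol
Product: 14 1-methoxy-3,5-bis(methoxymethoxy)benzene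
Conditions: MOMCl (2.5 equiv), i-Pr2NEt, CH2Cl2, 0 °C → rt
Reagents that add atoms: chloromethyl methyl ether, COCCl
Why: Acetal protection of both phenols gives two cooperating directing groups for the ortho-metalation at the carbon between them.

Step 10
Reactants: 12 (2S,6S)-6-[4-(TBSO)phenyl]-2-{2-[4-(TBSO)phenyl]ethyl}-3,6-dihydro-2H-pyran; 14 1-methoxy-3,5-bis(methoxymethoxy)benzene
Product: 17 (3S,5S,6E)-1,7-bis[4-(TBSO)phenyl]-5-[4-methoxy-2,6-bis(methoxymethoxy)phenyl]hept-6-en-3-ol, via aryllithium 15 (not isolated), via aryl Grignard 16 (not isolated)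
Conditions: 14 (1.6 equiv), n-BuLi, THF, 0 °C; MgBr2·OEt2; then 12, Ni(cod)2 (10 mol %), DPEphos (12 mol %), toluene–THF, 0 °C → rt; aq NH4Cl
Reagents that add atoms: none
Why: Proposed new method: a zerovalent-nickel-catalysed stereospecific ring-opening SN2' Kumada arylation of a cyclic allylic benzylic ether, in which magnesium-assisted oxidative addition of nickel into the doubly activated C6–O bond of the diequatorial half-chair occurs anti to oxygen and gives an η3-allylnickel alkoxide with the aryl group syn (hence the E-styrene); the tethered magnesium alkoxide and retention of styrene conjugation steer reductive elimination of the hindered aryl to C4 on the nickel face, anti to both ring substituents, so the cis-(2S,6S) ring transfers its chirality to the new (5S) centre while the (3S) carbinol is only unmasked; the closest known reactions are the stereospecific nickel-catalysed Kumada ring opening of 2-aryltetrahydropyrans (inversion at the benzylic carbon) and nickel-catalysed Grignard substitution of acyclic allylic ethers.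

Step 11
Reactants: 17 (3S,5S,6E)-1,7-bis[4-(TBSO)phenyl]-5-[4-methoxy-2,6-bis(methoxymethoxy)phenyl]hept-6-en-3-ol
Product: 18 (3S,5S,6E)-3-(TBSO)-1,7-bis[4-(TBSO)phenyl]-5-[4-methoxy-2,6-bis(methoxymethoxy)phenyl]hept-6-ene
Conditions: TBSCl, imidazole, DMAP (cat.), DMF, 40 °C
Reagents that add atoms: tert-butyldimethylsilyl chloride, CC(C)(C)[Si](C)(C)Cl
Why: Silylation of the secondary alcohol removes the only acidic and nucleophilic OH before bromination and lithiation; no stereocentre is affected.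

Step 12
Reactants: 18 (3S,5S,6E)-3-(TBSO)-1,7-bis[4-(TBSO)phenyl]-5-[4-methoxy-2,6-bis(methoxymethoxy)phenyl]hept-6-ene
Product: 19 (3S,5S,6E)-5-[3-bromo-4-methoxy-2,6-bis(methoxymethoxy)phenyl]-3-(TBSO)-1,7-bis[4-(TBSO)phenyl]hept-6-ene
Conditions: NBS (1.0 equiv), CH2Cl2, −78 → −40 °C, dark
Reagents that add atoms: N-bromosuccinimide, O=C1CCC(=O)N1Br
Why: Electrophilic aromatic bromination, where the trioxygenated ring A is far more nucleophilic than the 1,2-disubstituted styrene or the mono-oxygenated rings and its two free positions are equivalent, so one equivalent gives a single monobromide.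

Step 13
Reactants: 19 (3S,5S,6E)-5-[3-bromo-4-methoxy-2,6-bis(methoxymethoxy)phenyl]-3-(TBSO)-1,7-bis[4-(TBSO)phenyl]hept-6-ene
Product: 21 1-{3-[(1E,3S,5S)-5-(TBSO)-1,7-bis(4-TBSO-phenyl)hept-1-en-3-yl]-6-methoxy-2,4-bis(methoxymethoxy)phenyl}ethan-1-one, via aryllithium 20 (not isolated)
Conditions: n-BuLi (1.1 equiv), THF, −78 °C, 10 min; MeC(O)N(OMe)Me, −78 → 0 °C; aq NH4Cl
Reagents that add atoms: N-methoxy-N-methylacetamide, CC(=O)N(C)OC
Why: Bromine–lithium exchange at −78 °C outruns deprotonation of the benzylic allylic C–H, and the Weinreb ketone synthesis stops at the chelated tetrahedral adduct, giving the methyl ketone without over-addition.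

Step 14
Reactants: 21 1-{3-[(1E,3S,5S)-5-(TBSO)-1,7-bis(4-TBSO-phenyl)hept-1-en-3-yl]-6-methoxy-2,4-bis(methoxymethoxy)phenyl}ethan-1-one
Product: 22 1-{3-[(1E,3S,5S)-5-(TBSO)-1,7-bis(4-TBSO-phenyl)hept-1-en-3-yl]-2-hydroxy-6-methoxy-4-(methoxymethoxy)phenyl}ethan-1-one
Conditions: MgBr2·OEt2 (3 equiv), Et2O–CH2Cl2, 0 °C → rt; H2O
Reagents that add atoms: none
Why: Chelation-controlled Lewis acid acetal cleavage, in which magnesium held between the ketone and the ortho MOM oxygens removes only that MOM group and leaves the para MOM and the silyl ethers.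

Step 15
Reactants: 22 1-{3-[(1E,3S,5S)-5-(TBSO)-1,7-bis(4-TBSO-phenyl)hept-1-en-3-yl]-2-hydroxy-6-methoxy-4-(methoxymethoxy)phenyl}ethan-1-one
Product: 24 8-[(1E,3S,5S)-5-(TBSO)-1,7-bis(4-TBSO-phenyl)hept-1-en-3-yl]-5-methoxy-7-(methoxymethoxy)-4H-chromen-4-one, via enaminone 23 (not isolated)
Conditions: Me2NCH(OMe)2, toluene, 90 °C; evaporate; AcOH, CH2Cl2, 40 °C
Reagents that add atoms: N,N-dimethylformamide dimethyl acetal, COC(OC)N(C)C
Why: Condensation of the methyl ketone with the amide acetal gives the enaminone, and acid-induced conjugate addition of the free phenol with loss of dimethylamine closes ring C as the chromone.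

Step 16
Reactants: 24 8-[(1E,3S,5S)-5-(TBSO)-1,7-bis(4-TBSO-phenyl)hept-1-en-3-yl]-5-methoxy-7-(methoxymethoxy)-4H-chromen-4-one; 25 [4-(TBSO)phenyl]boronic acid
Product: 26 (2S)-2-[4-(TBSO)phenyl]-8-[(1E,3S,5S)-5-(TBSO)-1,7-bis(4-TBSO-phenyl)hept-1-en-3-yl]-5-methoxy-7-(methoxymethoxy)-2,3-dihydro-4H-chromen-4-one
Conditions: 25 (3 equiv), [Rh(OH)(cod)]2 (3 mol %), (S)-MeO-F12-BIPHEP (7 mol %), CH2Cl2–H2O (10:1), rt
Reagents that add atoms: none
Why: Rhodium-catalysed asymmetric 1,4-addition of an arylboronic acid (Hayashi–Miyaura reaction) to the chromone, where the aryl–rhodium bisphosphine adds across C2=C3 on the face dictated by the (S)-biaryl ligand (the same sense that gives (S)-3-arylcyclohexanones), setting (2S) under catalyst control remote from the side-chain centres.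

Step 17
Reactants: 26 (2S)-2-[4-(TBSO)phenyl]-8-[(1E,3S,5S)-5-(TBSO)-1,7-bis(4-TBSO-phenyl)hept-1-en-3-yl]-5-methoxy-7-(methoxymethoxy)-2,3-dihydro-4H-chromen-4-one
Product: 28 (2S)-7-hydroxy-2-[4-(TBSO)phenyl]-8-[(1E,3S,5S)-5-(TBSO)-1,7-bis(4-TBSO-phenyl)hept-1-en-3-yl]-5-methoxy-2,3-dihydro-4H-chromen-4-one, via aryl trimethylsilyl ether 27 (not isolated)
Conditions: TMSOTf (3 equiv), 2,2'-bipyridyl (4 equiv), CH2Cl2, 0 °C; then H2O, rt
Reagents that add atoms: none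
Why: Silyl triflate–bipyridyl cleavage of the aryl MOM ether runs through the aryl silyl ether without protic acid, which avoids acid-catalysed addition of OH groups across the electron-rich styrene and leaves C2 and the TBS ethers intact.

Step 18
Reactants: 28 (2S)-7-hydroxy-2-[4-(TBSO)phenyl]-8-[(1E,3S,5S)-5-(TBSO)-1,7-bis(4-TBSO-phenyl)hept-1-en-3-yl]-5-methoxy-2,3-dihydro-4H-chromen-4-one
Product: 29 (2S)-7-hydroxy-8-[(1E,3S,5S)-5-hydroxy-1,7-bis(4-hydroxyphenyl)hept-1-en-3-yl]-2-(4-hydroxyphenyl)-5-methoxy-2,3-dihydro-4H-chromen-4-one (CNP0191649.2)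
Conditions: Et3N·3HF (excess), THF–MeCN, 0 °C → rt
Reagents that add atoms: none
Why: Fluoride-driven desilylation of the three aryl and one alkyl TBS ethers under nearly neutral buffered conditions, so neither retro-oxa-Michael epimerisation at C2 nor acid-induced cyclisation onto the styrene occurs.

## Compound list

1 | methyl 3-(4-hydroxyphenyl)propanoate | COC(=O)CCc1ccc(O)cc1 | starting material
2 | methyl 3-[4-(TBSO)phenyl]propanoate | COC(=O)CCc1ccc(O[Si](C)(C)C(C)(C)C)cc1 | intermediate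
3 | 3-[4-(TBSO)phenyl]propanal | O=CCCc1ccc(O[Si](C)(C)C(C)(C)C)cc1 | intermediate
4 | (3S)-1-[4-(TBSO)phenyl]hex-5-en-3-ol | C=CC[C@@H](O)CCc1ccc(O[Si](C)(C)C(C)(C)C)cc1 | intermediate
5 | methyl (2E)-3-(4-hydroxyphenyl)prop-2-enoate | COC(=O)/C=C/c1ccc(O)cc1 | starting material
6 | methyl (2E)-3-[4-(TBSO)phenyl]prop-2-enoate | COC(=O)/C=C/c1ccc(O[Si](C)(C)C(C)(C)C)cc1 | intermediate
7 | (2E)-3-[4-(TBSO)phenyl]prop-2-en-1-ol | OC/C=C/c1ccc(O[Si](C)(C)C(C)(C)C)cc1 | intermediate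
8 | tert-butyl (2E)-3-[4-(TBSO)phenyl]prop-2-en-1-yl carbonate | CC(C)(C)OC(=O)OC/C=C/c1ccc(O[Si](C)(C)C(C)(C)C)cc1 | intermediate
9 | lithium (3S)-1-[4-(TBSO)phenyl]hex-5-en-3-olate | [Li+].C=CC[C@@H]([O-])CCc1ccc(O[Si](C)(C)C(C)(C)C)cc1 | intermediate
10 | copper (3S)-1-[4-(TBSO)phenyl]hex-5-en-3-olate (CuOR, monovalent copper) | C=CC[C@@H](O[Cu])CCc1ccc(O[Si](C)(C)C(C)(C)C)cc1 | intermediate
11 | (3S)-1-[4-(TBSO)phenyl]hex-5-en-3-yl (1S)-1-[4-(TBSO)phenyl]prop-2-en-1-yl ether | C=C[C@@H](c1ccc(O[Si](C)(C)C(C)(C)C)cc1)O[C@H](CC=C)CCc1ccc(O[Si](C)(C)C(C)(C)C)cc1 | intermediate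
12 | (2S,6S)-6-[4-(TBSO)phenyl]-2-{2-[4-(TBSO)phenyl]ethyl}-3,6-dihydro-2H-pyran (2,6-cis) | CC(C)(C)[Si](C)(C)Oc1ccc(cc1)[C@@H]1C=CC[C@H](CCc2ccc(O[Si](C)(C)C(C)(C)C)cc2)O1 | intermediate
13 | 5-methoxybenzene-1,3-diol | COc1cc(O)cc(O)c1 | starting material
14 | 1-methoxy-3,5-bis(methoxymethoxy)benzene | COCOc1cc(OC)cc(OCOC)c1 | intermediate
15 | [4-methoxy-2,6-bis(methoxymethoxy)phenyl]lithium | [Li]c1c(OCOC)cc(OC)cc1OCOC | intermediate
16 | [4-methoxy-2,6-bis(methoxymethoxy)phenyl]magnesium bromide | Br[Mg]c1c(OCOC)cc(OC)cc1OCOC | intermediate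
17 | (3S,5S,6E)-1,7-bis[4-(TBSO)phenyl]-5-[4-methoxy-2,6-bis(methoxymethoxy)phenyl]hept-6-en-3-ol | COCOc1cc(OC)cc(OCOC)c1[C@H](/C=C/c1ccc(O[Si](C)(C)C(C)(C)C)cc1)C[C@@H](O)CCc1ccc(O[Si](C)(C)C(C)(C)C)cc1 | intermediate
18 | (3S,5S,6E)-3-(TBSO)-1,7-bis[4-(TBSO)phenyl]-5-[4-methoxy-2,6-bis(methoxymethoxy)phenyl]hept-6-ene | COCOc1cc(OC)cc(OCOC)c1[C@H](/C=C/c1ccc(O[Si](C)(C)C(C)(C)C)cc1)C[C@@H](O[Si](C)(C)C(C)(C)C)CCc1ccc(O[Si](C)(C)C(C)(C)C)cc1 | intermediate
19 | (3S,5S,6E)-5-[3-bromo-4-methoxy-2,6-bis(methoxymethoxy)phenyl]-3-(TBSO)-1,7-bis[4-(TBSO)phenyl]hept-6-ene | COCOc1c(Br)c(OC)cc(OCOC)c1[C@H](/C=C/c1ccc(O[Si](C)(C)C(C)(C)C)cc1)C[C@@H](O[Si](C)(C)C(C)(C)C)CCc1ccc(O[Si](C)(C)C(C)(C)C)cc1 | intermediate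
20 | aryllithium from 19 (Li in place of Br) | COCOc1c([Li])c(OC)cc(OCOC)c1[C@H](/C=C/c1ccc(O[Si](C)(C)C(C)(C)C)cc1)C[C@@H](O[Si](C)(C)C(C)(C)C)CCc1ccc(O[Si](C)(C)C(C)(C)C)cc1 | intermediate
21 | 1-{3-[(1E,3S,5S)-5-(TBSO)-1,7-bis(4-TBSO-phenyl)hept-1-en-3-yl]-6-methoxy-2,4-bis(methoxymethoxy)phenyl}ethan-1-one | COCOc1c(C(C)=O)c(OC)cc(OCOC)c1[C@H](/C=C/c1ccc(O[Si](C)(C)C(C)(C)C)cc1)C[C@@H](O[Si](C)(C)C(C)(C)C)CCc1ccc(O[Si](C)(C)C(C)(C)C)cc1 | intermediate
22 | 1-{3-[(1E,3S,5S)-5-(TBSO)-1,7-bis(4-TBSO-phenyl)hept-1-en-3-yl]-2-hydroxy-6-methoxy-4-(methoxymethoxy)phenyl}ethan-1-one | COCOc1cc(OC)c(C(C)=O)c(O)c1[C@H](/C=C/c1ccc(O[Si](C)(C)C(C)(C)C)cc1)C[C@@H](O[Si](C)(C)C(C)(C)C)CCc1ccc(O[Si](C)(C)C(C)(C)C)cc1 | intermediate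
23 | (2E)-3-(dimethylamino)-1-{3-[(1E,3S,5S)-5-(TBSO)-1,7-bis(4-TBSO-phenyl)hept-1-en-3-yl]-2-hydroxy-6-methoxy-4-(methoxymethoxy)phenyl}prop-2-en-1-one | COCOc1cc(OC)c(C(=O)/C=C/N(C)C)c(O)c1[C@H](/C=C/c1ccc(O[Si](C)(C)C(C)(C)C)cc1)C[C@@H](O[Si](C)(C)C(C)(C)C)CCc1ccc(O[Si](C)(C)C(C)(C)C)cc1 | intermediate
24 | 8-[(1E,3S,5S)-5-(TBSO)-1,7-bis(4-TBSO-phenyl)hept-1-en-3-yl]-5-methoxy-7-(methoxymethoxy)-4H-chromen-4-one | COCOc1cc(OC)c2C(=O)C=COc2c1[C@H](/C=C/c1ccc(O[Si](C)(C)C(C)(C)C)cc1)C[C@@H](O[Si](C)(C)C(C)(C)C)CCc1ccc(O[Si](C)(C)C(C)(C)C)cc1 | intermediate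
25 | [4-(TBSO)phenyl]boronic acid | CC(C)(C)[Si](C)(C)Oc1ccc(B(O)O)cc1 | starting material
26 | (2S)-2-[4-(TBSO)phenyl]-8-[(1E,3S,5S)-5-(TBSO)-1,7-bis(4-TBSO-phenyl)hept-1-en-3-yl]-5-methoxy-7-(methoxymethoxy)-2,3-dihydro-4H-chromen-4-one | COc1cc(OCOC)c([C@H](/C=C/c2ccc(O[Si](C)(C)C(C)(C)C)cc2)C[C@@H](O[Si](C)(C)C(C)(C)C)CCc2ccc(O[Si](C)(C)C(C)(C)C)cc2)c2c1C(=O)C[C@@H](c1ccc(O[Si](C)(C)C(C)(C)C)cc1)O2 | intermediate
27 | 7-O-trimethylsilyl analogue of 26 (OSiMe3 in place of OMOM) | COc1cc(O[Si](C)(C)C)c([C@H](/C=C/c2ccc(O[Si](C)(C)C(C)(C)C)cc2)C[C@@H](O[Si](C)(C)C(C)(C)C)CCc2ccc(O[Si](C)(C)C(C)(C)C)cc2)c2c1C(=O)C[C@@H](c1ccc(O[Si](C)(C)C(C)(C)C)cc1)O2 | intermediate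
28 | (2S)-7-hydroxy-2-[4-(TBSO)phenyl]-8-[(1E,3S,5S)-5-(TBSO)-1,7-bis(4-TBSO-phenyl)hept-1-en-3-yl]-5-methoxy-2,3-dihydro-4H-chromen-4-one | COc1cc(O)c([C@H](/C=C/c2ccc(O[Si](C)(C)C(C)(C)C)cc2)C[C@@H](O[Si](C)(C)C(C)(C)C)CCc2ccc(O[Si](C)(C)C(C)(C)C)cc2)c2c1C(=O)C[C@@H](c1ccc(O[Si](C)(C)C(C)(C)C)cc1)O2 | intermediate
29 | (2S)-7-hydroxy-8-[(1E,3S,5S)-5-hydroxy-1,7-bis(4-hydroxyphenyl)hept-1-en-3-yl]-2-(4-hydroxyphenyl)-5-methoxy-2,3-dihydro-4H-chromen-4-one | COc1cc(O)c([C@H](/C=C/c2ccc(O)cc2)C[C@@H](O)CCc2ccc(O)cc2)c2c1C(=O)C[C@@H](c1ccc(O)cc1)O2 | target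

## Step count and risk

Total steps: 18. Longest linear sequence: 14 (steps 1, 2, 3, 7, 8, 10, 11, 12, 13, 14, 15, 16, 17, 18).

The three steps most likely to fail:

**Step 10 (the proposed ring-opening arylation).** Risks are attack at the benzylic allyl terminus, ionisation without nickel (loss of stereospecificity) and slow transmetalation of the hindered Grignard. The fallback uses known chemistry, sets out from 4 and the Grignard 16, and comes back at 18. Alcohol 4 is acylated with acryloyl chloride and Et3N to the acrylate ester F1, and ring-closing metathesis with the second-generation Grubbs catalyst gives the unsaturated lactone F2. A CuBr·SMe2-catalysed conjugate addition of 16 (THF, −40 °C) enters anti to the C6 side chain and gives the trans-4,6 lactone F3, which carries both side-chain stereocentres in the required (S,S) relationship. The aryllithium F4, made from 1-bromo-4-(tert-butyldimethylsilyloxy)benzene and n-BuLi, adds once to the lactone carbonyl at −78 °C to give the hydroxy ketone F5. Silylation with TBSCl and imidazole gives the silyl ether ketone F6, NaBH4 gives the benzylic alcohol F7 as both C1 epimers, and dehydration with the Burgess reagent gives the E-styrene 18. This costs seven operations in place of steps 4 to 8, 10 and 11.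

**Step 12 (bromination next to an electron-rich styrene).** The risk is bromination or bromo-functionalisation of the alkene. The fallback sets out from 18 and comes back at 21. Vilsmeier–Haack formylation (POCl3, DMF, 0 °C; aq NaOAc) uses a much weaker electrophile that reacts only with the trioxygenated ring and gives the aldehyde F8. MeMgBr gives the secondary benzylic alcohol F9 as both epimers, and MnO2 oxidation gives the methyl ketone 21.

**Step 16 (conjugate addition to an electron-rich, 8-substituted chromone).** Risks are low conversion and 1,2-addition. The fallback sets out from 22 and comes back at 26. Aldol condensation of 22 with 4-(tert-butyldimethylsilyloxy)benzaldehyde (pyrrolidine, toluene, 60 °C) gives the 2'-hydroxychalcone F10. Intramolecular oxa-Michael closure (NaOAc, EtOH, 50 °C) gives 26 together with its C2 epimer, the (2R)-flavanone F11. The two are diastereomers and are separated by preparative HPLC; F11 is re-opened to F10 with DBU and recycled, so C2 is secured by separation and recycling instead of by catalysis.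

## Further compounds

F1 | step 10 | (3S)-1-[4-(TBSO)phenyl]hex-5-en-3-yl prop-2-enoate | C=CC(=O)O[C@H](CC=C)CCc1ccc(O[Si](C)(C)C(C)(C)C)cc1
F2 | step 10 | (6S)-6-{2-[4-(TBSO)phenyl]ethyl}-5,6-dihydro-2H-pyran-2-one | O=C1C=CC[C@H](CCc2ccc(O[Si](C)(C)C(C)(C)C)cc2)O1
F3 | step 10 | (4S,6S)-4-[4-methoxy-2,6-bis(methoxymethoxy)phenyl]-6-{2-[4-(TBSO)phenyl]ethyl}oxan-2-one | O=C1C[C@@H](c2c(OCOC)cc(OC)cc2OCOC)C[C@H](CCc2ccc(O[Si](C)(C)C(C)(C)C)cc2)O1
F4 | step 10 | [4-(TBSO)phenyl]lithium | [Li]c1ccc(O[Si](C)(C)C(C)(C)C)cc1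
F5 | step 10 | (3S,5S)-5-hydroxy-3-[4-methoxy-2,6-bis(methoxymethoxy)phenyl]-1,7-bis[4-(TBSO)phenyl]heptan-1-one | O=C(C[C@@H](c1c(OCOC)cc(OC)cc1OCOC)C[C@@H](O)CCc1ccc(O[Si](C)(C)C(C)(C)C)cc1)c1ccc(O[Si](C)(C)C(C)(C)C)cc1
F6 | step 10 | (3S,5S)-5-(TBSO)-3-[4-methoxy-2,6-bis(methoxymethoxy)phenyl]-1,7-bis[4-(TBSO)phenyl]heptan-1-one | O=C(C[C@@H](c1c(OCOC)cc(OC)cc1OCOC)C[C@@H](O[Si](C)(C)C(C)(C)C)CCc1ccc(O[Si](C)(C)C(C)(C)C)cc1)c1ccc(O[Si](C)(C)C(C)(C)C)cc1
F7 | step 10 | 5-(TBSO)-3-[4-methoxy-2,6-bis(methoxymethoxy)phenyl]-1,7-bis[4-(TBSO)phenyl]heptan-1-ol, C3 and C5 as in F6, both C1 epimers | OC(C[C@@H](c1c(OCOC)cc(OC)cc1OCOC)C[C@@H](O[Si](C)(C)C(C)(C)C)CCc1ccc(O[Si](C)(C)C(C)(C)C)cc1)c1ccc(O[Si](C)(C)C(C)(C)C)cc1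
F8 | step 12 | 3-[(1E,3S,5S)-5-(TBSO)-1,7-bis(4-TBSO-phenyl)hept-1-en-3-yl]-6-methoxy-2,4-bis(methoxymethoxy)benzaldehyde | COCOc1c(C=O)c(OC)cc(OCOC)c1[C@H](/C=C/c1ccc(O[Si](C)(C)C(C)(C)C)cc1)C[C@@H](O[Si](C)(C)C(C)(C)C)CCc1ccc(O[Si](C)(C)C(C)(C)C)cc1
F9 | step 12 | 1-{3-[(1E,3S,5S)-5-(TBSO)-1,7-bis(4-TBSO-phenyl)hept-1-en-3-yl]-6-methoxy-2,4-bis(methoxymethoxy)phenyl}ethan-1-ol, both carbinol epimers | COCOc1c(C(C)O)c(OC)cc(OCOC)c1[C@H](/C=C/c1ccc(O[Si](C)(C)C(C)(C)C)cc1)C[C@@H](O[Si](C)(C)C(C)(C)C)CCc1ccc(O[Si](C)(C)C(C)(C)C)cc1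
F10 | step 16 | (2E)-1-{3-[(1E,3S,5S)-5-(TBSO)-1,7-bis(4-TBSO-phenyl)hept-1-en-3-yl]-2-hydroxy-6-methoxy-4-(methoxymethoxy)phenyl}-3-[4-(TBSO)phenyl]prop-2-en-1-one | COCOc1cc(OC)c(C(=O)/C=C/c2ccc(O[Si](C)(C)C(C)(C)C)cc2)c(O)c1[C@H](/C=C/c1ccc(O[Si](C)(C)C(C)(C)C)cc1)C[C@@H](O[Si](C)(C)C(C)(C)C)CCc1ccc(O[Si](C)(C)C(C)(C)C)cc1
F11 | step 16 | (2R)-epimer of 26 | COc1cc(OCOC)c([C@H](/C=C/c2ccc(O[Si](C)(C)C(C)(C)C)cc2)C[C@@H](O[Si](C)(C)C(C)(C)C)CCc2ccc(O[Si](C)(C)C(C)(C)C)cc2)c2c1C(=O)C[C@H](c1ccc(O[Si](C)(C)C(C)(C)C)cc1)O2
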